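**Retrosynthetic overview**
1. Numbering: bicyclo[6.1.0]nonane core with C1/C8 = cyclopropane ring-fusion CH, C9 = cyclopropane CH2, C2 = CHMe, C3 = CH2, C4 = CH–OAc, C5 = CH bearing the side chain, C6/C7 = α/β carbons of the butenolide. Late stage: acetate ⇐ C4 alcohol ⇐ C4 ketone; butenolide ⇐ lactonisation of a (6Z)-6-carboxylate-7-silyloxymethyl enoate; C2–Me ⇐ Me2CuLi on a C2=C3 enone; C5 ⇐ enolate protonation.
2. Key disconnection: the eight-membered ring is cut at C5–C6 and C1–C2 (C7–C8 forms in the same event) into 2-siloxydiene 4 (C2–C5, from (R)-citronellal), ynoate 6 (C6, C7 and both lactone carbons) and cyclopropene 8 (C1, C8, C9), joined by one rhodium-catalysed [4+2+2] cycloaddition.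
3. Enabling feature: round the eight-membered ring a cis-fused cyclopropane edge (C1–C8), a tetrasubstituted enoate C=C (C6=C7) and a four-carbon unit oxygenated at an inner carbon (C2–C5, O on C4) follow one another, which is the pattern strained ene + alkyne + 2-oxy-1,3-diene. Release of the cyclopropene π-strain drives the union while the three-membered ring survives.
4. Ring order: cyclopropane (carried in with 8) and eight-membered ring together in step 6, butenolide in step 10.

Key step: step 6

The BINAP enantiomer is chosen to induce the (1S,8S)-cyclopropane in step 6. Compounds 1, 5 and 7 are commercial.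

Step 1
Reactants: 1 (R)-citronellal
Product: 2 (5R)-5,9-dimethyldeca-1,8-dien-3-ol (C3 epimers)
Conditions: CH2=CHMgBr, THF, −78 to 0 °C; then H2O
Reagents that add atoms: vinylmagnesium bromide C=C[Mg]Br
Why: Grignard 1,2-addition to the aldehyde; the new carbinol centre forms as both epimers, which is harmless because it becomes the ketone carbon in step 2.

Step 2
Reactants: 2 (5R)-5,9-dimethyldeca-1,8-dien-3-ol
Product: 3 (5R)-5,9-dimethyldeca-1,8-dien-3-one
Conditions: Dess–Martin periodinane, CH2Cl2, 0 °C
Reagents that add atoms: none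
Why: Dess–Martin oxidation converts the secondary allylic alcohol into the vinyl ketone under neutral conditions that leave the trisubstituted alkene and the side-chain stereocentre untouched.

Step 3
Reactants: 3 (5R)-5,9-dimethyldeca-1,8-dien-3-one
Product: 4 tert-butyl{[(3Z,5R)-5,9-dimethyldeca-1,3,8-trien-3-yl]oxy}dimethylsilane
Conditions: t-BuMe2SiOTf, Et3N, CH2Cl2, −78 to 0 °C
Reagents that add atoms: tert-butyldimethylsilyl trifluoromethanesulfonate CC(C)(C)[Si](C)(C)OS(=O)(=O)C(F)(F)F
Why: Soft enolisation with a silyl triflate and a tertiary amine silylates the only enolisable α-CH2 and gives the 2-siloxy-1,3-diene (silyl enol ether formation), the Z enol ether being favoured by allylic 1,3-strain although its geometry is not carried into the target.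

Step 4
Reactants: 5 methyl 4-hydroxybut-2-ynoate
Product: 6 methyl 4-[(tert-butyldimethylsilyl)oxy]but-2-ynoate
Conditions: t-BuMe2SiCl, imidazole, CH2Cl2, 0 °C to rt
Reagents that add atoms: tert-butyldimethylsilyl chloride CC(C)(C)[Si](C)(C)Cl
Why: Standard silylation of a primary propargylic alcohol (silyl ether protection) masks the future lactone oxygen.

Step 5
Reactants: 7 allyl chloride
Product: 8 cyclopropene
Conditions: NaN(SiMe3)2, toluene, 110 °C, product swept into ClCH2CH2Cl at −78 °C
Reagents that add atoms: none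
Why: Base-induced 1,3-dehydrochlorination of allyl chloride (α-elimination to the vinylcarbene and ring closure) is the established preparation of cyclopropene, which is kept cold in solution and used at once.

Step 6
Reactants: 4 tert-butyl{[(3Z,5R)-5,9-dimethyldeca-1,3,8-trien-3-yl]oxy}dimethylsilane; 6 methyl 4-[(tert-butyldimethylsilyl)oxy]but-2-ynoate; 8 cyclopropene
Product: 9 methyl (1S,3E,6Z,8S)-4-[(tert-butyldimethylsilyl)oxy]-7-{[(tert-butyldimethylsilyl)oxy]methyl}-5-[(2R)-6-methylhept-5-en-2-yl]bicyclo[6.1.0]nona-3,6-diene-6-carboxylate (C5 epimers)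
Conditions: [Rh(cod)2]BF4 (5 mol %), the appropriate BINAP enantiomer (5 mol %), pre-activated with H2, ClCH2CH2Cl, 0 °C to rt, slow addition of 6 and 8
Reagents that add atoms: none
Why: Proposed new method: oxidative cyclisation of ynoate 6 and the strained cyclopropene 8 at cationic monovalent rhodium is expected to give a cyclopropane-fused rhodacyclopentene (new C7–C8 bond, rhodium on C6 and C1), diene 4 then inserts through its unsubstituted CH2 terminus into the Rh–C1(sp3) bond (new C1–C2 bond) to give an η3-2-siloxyallyl rhodium species spanning C3–C5, and C(sp2)–C(sp3) reductive elimination at the distal allyl terminus forms C5–C6 and frees the catalyst; the closest known reaction types are the rhodium-catalysed [4+2+2] cycloadditions of 1,6-enynes with 1,3-dienes and of diene-enes with alkynes, the cobalt-catalysed fully intermolecular [4+2+2] of a diene with two alkynes, and the use of cyclopropene as the ene partner in intermolecular Pauson–Khand reactions. The eight-membered ring closes by the final reductive elimination from a seven-membered rhodacycle (formal [4+2+2]), whereas the three-membered ring is not formed here but carried over from 8, whose π-bond alone reacts, the loss of roughly half of the cyclopropene strain driving the first step. C1 and C8 arise by syn addition across the cyclopropene and are therefore cis, their absolute sense is set by the chiral bisphosphine in the enantio-determining oxidative cyclisation, which is remote from and independent of the side-chain stereocentre, and C5 is formed without control and is corrected in step 8. The step needs cross-selection among three π-partners and one regiochemistry: the strain of 8 makes it the fastest ene partner, the ester of 6 places rhodium on the α-carbon C6 and the new bond on the β-carbon C7, the single unhindered CH2 terminus of 4 directs insertion to C2, and slow addition of 6 and 8 keeps their homo-oligomerisation low.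

Step 7
Reactants: 9 methyl (1S,3E,6Z,8S)-4-[(tert-butyldimethylsilyl)oxy]-7-{[(tert-butyldimethylsilyl)oxy]methyl}-5-[(2R)-6-methylhept-5-en-2-yl]bicyclo[6.1.0]nona-3,6-diene-6-carboxylate
Product: 10 methyl (1S,2Z,6Z,8S)-7-{[(tert-butyldimethylsilyl)oxy]methyl}-5-[(2R)-6-methylhept-5-en-2-yl]-4-oxobicyclo[6.1.0]nona-2,6-diene-6-carboxylate (C5 epimers)
Conditions: Pd(OAc)2 (1.1 equiv), MeCN, 40 °C
Reagents that add atoms: none
Why: Saegusa–Ito oxidation: palladation of the silyl enol ether at C3 and β-hydride elimination towards C2, the only carbon that offers β-hydrogens, place the new enone at C2=C3 (Z, ring-enforced) without touching a stereocentre.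

Step 8
Reactants: 10 methyl (1S,2Z,6Z,8S)-7-{[(tert-butyldimethylsilyl)oxy]methyl}-5-[(2R)-6-methylhept-5-en-2-yl]-4-oxobicyclo[6.1.0]nona-2,6-diene-6-carboxylate
Product: 12 methyl (1S,2Z,5S,6Z,8S)-7-{[(tert-butyldimethylsilyl)oxy]methyl}-5-[(2R)-6-methylhept-5-en-2-yl]-4-oxobicyclo[6.1.0]nona-2,6-diene-6-carboxylate, via lithium dienolate 11 (not isolated)
Conditions: LiN(i-Pr)2, THF, −78 °C; then AcOH in THF, −78 °C
Reagents that add atoms: none
Why: α'-Deprotonation of the enone is regiospecific because C5–H is its only enolisable hydrogen, and kinetic C-protonation of the cross-conjugated dienolate from the face anti to the homoprenyl arm of the side chain in its allylic-1,3-strain-minimised conformer (diastereoselective enolate protonation) is expected to set C5 as S.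

Step 9
Reactants: 12 methyl (1S,2Z,5S,6Z,8S)-7-{[(tert-butyldimethylsilyl)oxy]methyl}-5-[(2R)-6-methylhept-5-en-2-yl]-4-oxobicyclo[6.1.0]nona-2,6-diene-6-carboxylate
Product: 13 methyl (1S,2R,5S,6Z,8S)-7-{[(tert-butyldimethylsilyl)oxy]methyl}-2-methyl-5-[(2R)-6-methylhept-5-en-2-yl]-4-oxobicyclo[6.1.0]non-6-ene-6-carboxylate
Conditions: Me2CuLi (from MeLi and CuI), Et2O, −78 °C; then H2O
Reagents that add atoms: lithium dimethylcuprate [Li+].C[Cu-]C
Why: Conjugate (1,4-) addition of Me2CuLi to the cis-cyclooctenone delivers methyl to C2 from the face opposite the neighbouring cyclopropane methylene C9 and opposite the C5 side chain, which should set C2 as R.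

Step 10
Reactants: 13 methyl (1S,2R,5S,6Z,8S)-7-{[(tert-butyldimethylsilyl)oxy]methyl}-2-methyl-5-[(2R)-6-methylhept-5-en-2-yl]-4-oxobicyclo[6.1.0]non-6-ene-6-carboxylate
Product: 15 keto butenolide (4-oxo analogue of the target; 1S,2R,5S,8S; C6 and C7 joined by a C(=O)–O–CH2 bridge with the carbonyl on C6), via hydroxy ester 14 (not isolated)
Conditions: HF·pyridine, THF, 0 °C to rt
Reagents that add atoms: none
Why: Fluoride cleavage of the primary silyl ether frees a (Z)-γ-hydroxy enoate that lactonises spontaneously (intramolecular transesterification) to the butenolide with loss of methanol, no stereocentre being touched.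

Step 11
Reactants: 15 keto butenolide
Product: 16 (4R)-alcohol (deacetyl target; 1S,2R,4R,5S,8S)
Conditions: LiBH(s-Bu)3, THF, −78 °C; then H2O
Reagents that add atoms: none
Why: Ketone reduction with a bulky trialkylborohydride takes place by attack on C4 from the ring face opposite the adjacent C5 side chain and should give the cis-related (4R)-alcohol, the tetrasubstituted butenolide being too hindered for conjugate reduction at −78 °C.

Step 12
Reactants: 16 (4R)-alcohol
Product: 17 target acetate (1S,2R,4R,5S,8S; side chain 2R)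
Conditions: Ac2O, pyridine, 4-(dimethylamino)pyridine (cat.), CH2Cl2, rt
Reagents that add atoms: acetic anhydride CC(=O)OC(C)=O
Why: Nucleophile-catalysed acylation (acetylation) of the secondary alcohol with retention at C4 gives the target acetate.

**Compound list**
1 | (R)-citronellal [(3R)-3,7-dimethyloct-6-enal] | O=CC[C@H](C)CCC=C(C)C | starting material
2 | (5R)-5,9-dimethyldeca-1,8-dien-3-ol (C3 epimers) | C=CC(O)C[C@H](C)CCC=C(C)C | intermediate
3 | (5R)-5,9-dimethyldeca-1,8-dien-3-one | C=CC(=O)C[C@H](C)CCC=C(C)C | intermediate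
4 | tert-butyl{[(3Z,5R)-5,9-dimethyldeca-1,3,8-trien-3-yl]oxy}dimethylsilane | C=C/C(O[Si](C)(C)C(C)(C)C)=C/[C@H](C)CCC=C(C)C | intermediate
5 | methyl 4-hydroxybut-2-ynoate | COC(=O)C#CCO | starting material
6 | methyl 4-[(tert-butyldimethylsilyl)oxy]but-2-ynoate | COC(=O)C#CCO[Si](C)(C)C(C)(C)C | intermediate
7 | allyl chloride (3-chloroprop-1-ene) | C=CCCl | starting material
8 | cyclopropene | C1=CC1 | intermediate
9 | methyl (1S,3E,6Z,8S)-4-[(tert-butyldimethylsilyl)oxy]-7-{[(tert-butyldimethylsilyl)oxy]methyl}-5-[(2R)-6-methylhept-5-en-2-yl]bicyclo[6.1.0]nona-3,6-diene-6-carboxylate (C5 epimers) | CC(C)(C)[Si](C)(C)O/C1=C/C[C@@H]2C[C@@H]2/C(CO[Si](C)(C)C(C)(C)C)=C(/C(=O)OC)C1[C@H](C)CCC=C(C)C | intermediate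
10 | methyl (1S,2Z,6Z,8S)-7-{[(tert-butyldimethylsilyl)oxy]methyl}-5-[(2R)-6-methylhept-5-en-2-yl]-4-oxobicyclo[6.1.0]nona-2,6-diene-6-carboxylate (C5 epimers) | O=C1/C=C\[C@@H]2C[C@@H]2/C(CO[Si](C)(C)C(C)(C)C)=C(/C(=O)OC)C1[C@H](C)CCC=C(C)C | intermediate
11 | lithium dienolate of 10 (C4–O–Li, C4=C5) | [Li+].[O-]C=1/C=C\[C@@H]2C[C@@H]2/C(CO[Si](C)(C)C(C)(C)C)=C(/C(=O)OC)C=1\[C@H](C)CCC=C(C)C | intermediate
12 | methyl (1S,2Z,5S,6Z,8S)-7-{[(tert-butyldimethylsilyl)oxy]methyl}-5-[(2R)-6-methylhept-5-en-2-yl]-4-oxobicyclo[6.1.0]nona-2,6-diene-6-carboxylate | O=C1/C=C\[C@@H]2C[C@@H]2/C(CO[Si](C)(C)C(C)(C)C)=C(/C(=O)OC)[C@@H]1[C@H](C)CCC=C(C)C | intermediate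
13 | methyl (1S,2R,5S,6Z,8S)-7-{[(tert-butyldimethylsilyl)oxy]methyl}-2-methyl-5-[(2R)-6-methylhept-5-en-2-yl]-4-oxobicyclo[6.1.0]non-6-ene-6-carboxylate | O=C1C[C@@H](C)[C@@H]2C[C@@H]2/C(CO[Si](C)(C)C(C)(C)C)=C(/C(=O)OC)[C@@H]1[C@H](C)CCC=C(C)C | intermediate
14 | methyl (1S,2R,5S,6Z,8S)-7-(hydroxymethyl)-2-methyl-5-[(2R)-6-methylhept-5-en-2-yl]-4-oxobicyclo[6.1.0]non-6-ene-6-carboxylate | O=C1C[C@@H](C)[C@@H]2C[C@@H]2/C(CO)=C(/C(=O)OC)[C@@H]1[C@H](C)CCC=C(C)C | intermediate
15 | keto butenolide (4-oxo analogue of the target; 1S,2R,5S,8S) | O=C1C[C@@H](C)[C@@H]2C[C@@H]2C2=C(C(=O)OC2)[C@@H]1[C@H](C)CCC=C(C)C | intermediate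
16 | (4R)-alcohol (deacetyl target; 1S,2R,4R,5S,8S) | O[C@@H]1C[C@@H](C)[C@@H]2C[C@@H]2C2=C(C(=O)OC2)[C@@H]1[C@H](C)CCC=C(C)C | intermediate
17 | target acetate (1S,2R,4R,5S,8S; side chain 2R) | CC(=O)O[C@@H]1C[C@@H](C)[C@@H]2C[C@@H]2C2=C(C(=O)OC2)[C@@H]1[C@H](C)CCC=C(C)C | target

Total step count: 12. Longest linear sequence: 10 steps (steps 1–3 and 6–12).

**Steps most likely to fail**

Step 6. The three-component cycloaddition may lose cross-selectivity among the three π-partners (oligomerisation of the cyclopropene, thermal or metal-catalysed [4+2] union of the diene with either 2π partner), or the rhodacycle may close a six-membered ring by reductive elimination at the proximal allyl terminus. The fallback builds the ring stepwise with known reactions; it sets out from cyclopropene 8 (using ynoate 6 and diene 4) and returns at enone 10. Copper-catalysed enantioselective syn-carbomagnesiation of 8 with CH2=CHMgBr (CuBr·SMe2, chiral bisphosphine) gives [(1S,2S)-2-ethenylcyclopropyl]magnesium bromide F1. Transmetallation with CuBr·SMe2 gives [(1S,2S)-2-ethenylcyclopropyl]copper F2, which adds syn across ynoate 6 at −78 °C to give the alkenylcopper adduct F3. Iodine converts F3 with retention into methyl (2E)-4-[(tert-butyldimethylsilyl)oxy]-3-[(1S,2S)-2-ethenylcyclopropyl]-2-iodobut-2-enoate F4. Palladium-catalysed α-alkenylation of silyl dienol ether 4 with F4 (Pd2(dba)3, P(t-Bu)3, Bu3SnF) gives the triene ketone methyl (2Z)-4-[(tert-butyldimethylsilyl)oxy]-2-[(5R)-5,9-dimethyl-3-oxodeca-1,8-dien-4-yl]-3-[(1S,2S)-2-ethenylcyclopropyl]but-2-enoate F5. Ring-closing metathesis of F5 (second-generation Grubbs catalyst) closes C2=C3 with loss of ethene and delivers 10.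

Step 8. Protonation of dienolate 11 may show poor facial selectivity, because the side-chain stereocentre distinguishes only a methyl from a primary alkyl group. The fallback puts C5 under reagent control; it sets out from 10 and returns at 12. Me3SiOTf and Et3N convert 10 into the isolated trimethylsilyl dienol ether methyl (1S,2Z,4E,6Z,8S)-7-{[(tert-butyldimethylsilyl)oxy]methyl}-5-[(2R)-6-methylhept-5-en-2-yl]-4-[(trimethylsilyl)oxy]bicyclo[6.1.0]nona-2,4,6-triene-6-carboxylate F6. F6 is protonated at −78 °C with a chiral Lewis acid-assisted Brønsted acid (BINOL·SnCl4, the known enantioselective protonation of silyl enol ethers), the handedness of the acid being chosen to give 12.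

Step 11. Hydride delivery to the C4 ketone may come from the wrong ring face, since the eight-membered ring is flexible and the C2 methyl lies on the face that must be attacked. The fallback uses inversion instead of direct delivery; it sets out from 15 and returns at target 17. Luche reduction (NaBH4, CeCl3·7H2O, MeOH, −78 °C) or whichever hydride favours the other face gives the (4S)-alcohol F7. A Mitsunobu reaction of F7 with acetic acid (PPh3, diisopropyl azodicarboxylate, THF) inverts C4 and installs the acetate in one operation, giving 17 without passing through 16.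

**Further compounds**
F1 | step 6 | [(1S,2S)-2-ethenylcyclopropyl]magnesium bromide | C=C[C@@H]1C[C@@H]1[Mg]Br
F2 | step 6 | [(1S,2S)-2-ethenylcyclopropyl]copper | C=C[C@@H]1C[C@@H]1[Cu]
F3 | step 6 | alkenylcopper adduct: methyl (2E)-4-[(tert-butyldimethylsilyl)oxy]-2-cuprio-3-[(1S,2S)-2-ethenylcyclopropyl]but-2-enoate | C=C[C@@H]1C[C@@H]1/C(CO[Si](C)(C)C(C)(C)C)=C([Cu])/C(=O)OC
F4 | step 6 | methyl (2E)-4-[(tert-butyldimethylsilyl)oxy]-3-[(1S,2S)-2-ethenylcyclopropyl]-2-iodobut-2-enoate | C=C[C@@H]1C[C@@H]1/C(CO[Si](C)(C)C(C)(C)C)=C(I)/C(=O)OC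
F5 | step 6 | methyl (2Z)-4-[(tert-butyldimethylsilyl)oxy]-2-[(5R)-5,9-dimethyl-3-oxodeca-1,8-dien-4-yl]-3-[(1S,2S)-2-ethenylcyclopropyl]but-2-enoate (epimers at the ketone α-carbon) | C=C[C@@H]1C[C@@H]1/C(CO[Si](C)(C)C(C)(C)C)=C(/C(=O)OC)C([C@H](C)CCC=C(C)C)C(=O)C=C
F6 | step 8 | methyl (1S,2Z,4E,6Z,8S)-7-{[(tert-butyldimethylsilyl)oxy]methyl}-5-[(2R)-6-methylhept-5-en-2-yl]-4-[(trimethylsilyl)oxy]bicyclo[6.1.0]nona-2,4,6-triene-6-carboxylate | C[Si](C)(C)OC=1/C=C\[C@@H]2C[C@@H]2/C(CO[Si](C)(C)C(C)(C)C)=C(/C(=O)OC)C=1\[C@H](C)CCC=C(C)C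
F7 | step 11 | (4S)-alcohol (C4 epimer of 16) | O[C@H]1C[C@@H](C)[C@@H]2C[C@@H]2C2=C(C(=O)OC2)[C@@H]1[C@H](C)CCC=C(C)C
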